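Follow the solid substrate first, in amber and in grey.

the same everywhere: temperature −20 °C
- amber: solid substrate 0.020 M; the very flask that is asked about, followed so far
- grey: solid substrate 0.013 M; run made earlier
- flask: solid substrate 0.020 M; time 12 h

| run | time / h | single ring / % | solid substrate / % |
|---|---|---|---|
| amber | 3.00 | 21 | 11 |
| amber | 6.00 | 25 | 1 |
| amber | 10.0 | 27 | 0 |
| amber | 12.0 | 26 | 0 |
| grey | 1.00 | 7 | 10 |
| grey | 2.00 | 19 | 0 |
| grey | 3.00 | 19 | 0 |
| grey | 4.00 | 33 | 0 |

(each reading ± 2 percentage points)

- ash: change nothing and wait 4.0 h more
- maple: at 12 h raise the temperature by 20 K, then wait 4.0 h
- alder: at 12 h take out 90% of the single ring then present, then wait 4.0 h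

- solid, in amounts per volume of the solution: solid substrate
- single ring that was removed still counts
- the numbers in the tables scatter by 2 percentage points (one standard deviation)
- at the start none of the solid substrate is in solution
- the earlier runs do not show what temperature does; that part of a forecast is a guess

* single ring, in percent of the solid substrate first charged, at 12 h
* the option that brings most further single ring ("none" if no option brings more than 2 percentage points) (ash / maple / alder / none)
* single ring present, with what was taken out counted in, in percent of the solid substrate first charged, after ash
* single ring present, with what was taken out counted in, in percent of the solid substrate first charged, after alder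

Question: how much solid has left each run? Answer: amber, the flask asked about, has lost 17.8 mM at 3.00 h. Grey has lost 11.7 mM at 1.00 h.

Question: what rule joins them? Answer: I take the first dissolving as instantly finished, a gulp G, and then a steady feed F, a zero-order supply, with both the same in the two runs. The feed rate F is the gap between the two losses over the gap between their times, 3.05 mM h⁻¹. So G is 8.65 mM. The clearing time is the charge less G, divided by F.

Question: two readings gave two constants, so where is the check? Answer: in the later readings. Grey should clear at 1.43 h, and it reads 0% at 2.00 h. Amber should clear at 3.72 h, and it reads 1% at 6.00 h.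

Question: what stands in amber at 12 h? Answer: its late single ring readings average 26.0%, so I commit to that. I expect ash to add less than 2 percentage points: by my rule the feed ends at 3.72 h, before 12 h, and the late readings show no trend beyond their scatter.

Question: is a flat ring a dead one? Answer: I read no answer in these readings. A flat line may be a dead end or a balance with something unseen, so I name no gain for maple or alder.

The forecast gives 26%, best none, 26% after ash and 27% after alder: “Warming has no substrate left to act on and is only a guess.”

The flask gives 25.4% and best maple. Counting what was taken out, it holds 24.6% after ash, 33.6% after alder and 37.2% after maple. The flat ring was no dead end, for alder adds 8.3 points. At 12.0 h the flask makes single ring, taken net, at 0.817 of the rate at which it uses it up, and starting material still stands at 6.82%. Isomer of the product stands at 23.5% then, and that pair has a relaxation half-life of 2.33 h by this step alone, short against 12 h.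

    starting material → single ring (k = 0.00250 min⁻¹, Ea = 82.0 kJ mol⁻¹)
    2 starting material → open dimer (k = 0.120 M⁻¹ min⁻¹, Ea = 53.0 kJ mol⁻¹)
    starting material + open dimer → open trimer (k = 0.670 M⁻¹ min⁻¹, Ea = 57.0 kJ mol⁻¹)
    open dimer → ring dimer (k = 0.00200 min⁻¹, Ea = 85.0 kJ mol⁻¹)
    single ring ⇌ isomer of the product (K = 1.30, k = 0.00280 min⁻¹, Ea = 86.0 kJ mol⁻¹, ΔH = −36.0 kJ mol⁻¹)
    solid substrate ⇌ starting material, rate k6*(cs6 - [starting material]) while solid is left; crystals form when [starting material] > cs6 (solubility = 9.60 mM, k = 0.180 min⁻¹)
    single ring → over-reaction product (k = 2.00 × 10⁻⁵ min⁻¹, Ea = 91.0 kJ mol⁻¹)
    (constants at −20 °C)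

On this flask, G and F leave 38.4% of the charge at 1.20 h, and the flask holds 38.3% solid substrate then. The neighbour flask is the same flask charged with 0.050 M. Its reckoned clearing time is 13.6 h, later than 12 h, so by the rule solid should remain at 9.50% of that charge. The neighbour flask gives single ring 19.5%. Its solid substrate stands at 9.08% at 12.0 h.

All runs were computed with constants of no real substance; the scatter is artificial.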